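## Retrosynthetic overview

1. Target ⇒ aryl benzyl ether hydrogenolysis and hydride removal of the auxiliary from a boron glycolate syn-aldol adduct; this aldol (aryloxyacetyl imide + O-benzylvanillin) sets the threo glycerol unit.
2. Aryloxyacetyl imide ⇒ alkylation of the single free (guaiacyl) phenol of a syringyl-O-benzyl furofuran with a bromoacetyl oxazolidinone.
3. Furofuran ⇒ carbonyl deletion (lactone → lactol → ether) from a cis-fused 2,6-diaryl bis-γ-lactone, which already holds both rings and all four ring stereocentres.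
4. Key step: bis-lactone ⇒ one-pot double boron syn-aldol/double lactonisation of a C2-symmetric succinyl bis-imide with two different aryl aldehydes (two C–C bonds, four stereocentres, rings A and B together).
5. Ring order: rings A and B of the dioxabicyclo[3.3.0]octane close together in step 2 and are never reopened; all six stereocentres come from (R)-4-benzyloxazolidin-2-one.

Assumption: the oxazolidinone, succinyl chloride, bromoacetyl bromide and the three aryl aldehydes are bought; lithium, boron and aluminium enolates, alkoxides and amides are treated as reactive forms of the numbered compounds and carry no numbers of their own.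

Numbering used in the text: C7/C7′ = aryl-bearing ring carbons, C8/C8′ = ring-fusion carbons, C9/C9′ = ring CH2O carbons, C7″–C9″ = glycerol chain.

## Route

Step 1
Reactants: 1 (R)-4-benzyl-1,3-oxazolidin-2-one; 2 succinyl chloride
Product: 3 1,4-bis[(4R)-4-benzyl-2-oxo-1,3-oxazolidin-3-yl]butane-1,4-dione
Conditions: 1 (2.05 equiv), n-BuLi (2.05 equiv), THF, −78 °C; 2 (1.0 equiv), −78 → 0 °C
Reagents that add atoms: none
Why: N-acylation of the lithiated oxazolidinone by a diacid chloride (standard imide formation) gives the C2-symmetric bis-imide; no new stereocentre.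

Step 2
Reactants: 3 succinyl bis-imide; 4 4-(benzyloxy)-3,5-dimethoxybenzaldehyde; 5 4-formyl-2-methoxyphenyl acetate (vanillin acetate)
Product: 7 (1R,2R,5R,6R)-2-(4-acetoxy-3-methoxyphenyl)-6-[4-(benzyloxy)-3,5-dimethoxyphenyl]-3,7-dioxabicyclo[3.3.0]octane-4,8-dione (cis-fused bis-lactone; both aryl groups exo), via bis-aldol diol 6 (not isolated)
Conditions: Bu2BOTf (2.2 equiv), iPr2NEt (2.6 equiv), CH2Cl2, −78 → 0 °C; 4 (1.0 equiv, slow addition), −78 °C; 5 (2.0 equiv), −78 → 0 °C; MeOH, aq. NaH2PO4/Na2HPO4 (pH 7), 0 °C (non-oxidative work-up, keeps the aryl acetate); crude, Et3N (0.5 equiv), CH2Cl2, 23 → 40 °C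
Reagents that add atoms: none
Why: Proposed new method: the bis(Z-dibutylboron enolate) of 3 should add first to 4 and then, more slowly because the remaining enolate now sits next to a fully substituted carbon, to 5 through two chair Zimmerman–Traxler transition states in which each (R)-benzyl oxazolidinone shields the same enolate face, so both syn aldols give the all-R diol 6, whose two benzylic hydroxyls each lie 1,4 to the opposite imide carbonyl and lactonise with loss of 1 to close rings A and B as the only possible cis-fused bis-lactone with both aryl groups exo (C7, C8, C8′ and C7′ all set here by the auxiliary); the closest known reaction types are the Evans boron syn-aldol, the aldol–lactonisation of succinate mono-imides to paraconic lactones and the double aldol–bislactonisation of succinate dianions with aryl aldehydes.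

Step 3
Reactants: 7 bis-lactone
Product: 9 4-[(1R,3aS,4R,6aS)-4-[4-(benzyloxy)-3,5-dimethoxyphenyl]tetrahydro-1H,3H-furo[3,4-c]furan-1-yl]-2-methoxyphenol, via bis-lactol 8 (not isolated)
Conditions: iBu2AlH (4.5 equiv), CH2Cl2, −78 °C; MeOH, aq. potassium sodium tartrate; crude, Et3SiH (6 equiv), BF3·OEt2 (3 equiv), CH2Cl2, −78 → −40 °C
Reagents that add atoms: none
Why: Lactone half-reduction followed by ionic hydrogenation of the cyclic oxocarbenium ions (lactol → ether deoxygenation) only replaces each C=O by CH2, so the four ring stereocentres are kept, and iBu2AlH also cleaves the aryl acetate to unmask the one phenol needed next.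

Step 4
Reactants: 1 (R)-4-benzyl-1,3-oxazolidin-2-one; 10 bromoacetyl bromide
Product: 11 (4R)-4-benzyl-3-(2-bromoacetyl)-1,3-oxazolidin-2-one
Conditions: n-BuLi (1.0 equiv), THF, −78 °C; 10 (1.1 equiv), −78 °C
Reagents that add atoms: none
Why: N-acylation of the lithiated oxazolidinone with an acid bromide, where acyl substitution is far faster than displacement of the α-bromide at −78 °C; no new stereocentre.

Step 5
Reactants: 9 furofuran phenol; 11 bromoacetyl imide
Product: 12 (4R)-4-benzyl-3-[2-(4-{(1R,3aS,4R,6aS)-4-[4-(benzyloxy)-3,5-dimethoxyphenyl]tetrahydro-1H,3H-furo[3,4-c]furan-1-yl}-2-methoxyphenoxy)acetyl]-1,3-oxazolidin-2-one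
Conditions: K2CO3 (1.5 equiv), acetone, 23 °C
Reagents that add atoms: none
Why: Williamson ether synthesis on an α-halo carbonyl: only the guaiacyl phenol is free (the syringyl oxygen is benzylated), and SN2 at the activated CH2Br outruns attack at the imide carbonyl, which is reversible for a phenoxide; no stereocentre is touched.

Step 6
Reactants: 12 aryloxyacetyl imide; 13 4-(benzyloxy)-3-methoxybenzaldehyde (O-benzylvanillin)
Product: 14 (4R)-4-benzyl-3-[(2R,3S)-3-[4-(benzyloxy)-3-methoxyphenyl]-3-hydroxy-2-(4-{(1R,3aS,4R,6aS)-4-[4-(benzyloxy)-3,5-dimethoxyphenyl]tetrahydro-1H,3H-furo[3,4-c]furan-1-yl}-2-methoxyphenoxy)propanoyl]-1,3-oxazolidin-2-one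
Conditions: iPr2NEt (1.5 equiv), Bu2BOTf (1.2 equiv), CH2Cl2, −78 → 0 °C; 13 (1.3 equiv), −78 → 0 °C; MeOH, aq. NaH2PO4/Na2HPO4 (pH 7), H2O2, 0 °C
Reagents that add atoms: none
Why: Evans boron glycolate syn-aldol: the Z-boron enolate adds to the aldehyde through a chair Zimmerman–Traxler transition state on the face left open by the (R)-benzyl group, setting C8″ and C7″ as 2R,3S (syn, which is threo), with the amine present before the boron triflate so the furofuran never meets free Lewis acid.

Step 7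
Reactants: 14 aldol adduct
Product: 15 (1S,2S)-1-[4-(benzyloxy)-3-methoxyphenyl]-2-(4-{(1R,3aS,4R,6aS)-4-[4-(benzyloxy)-3,5-dimethoxyphenyl]tetrahydro-1H,3H-furo[3,4-c]furan-1-yl}-2-methoxyphenoxy)propane-1,3-diol
Conditions: LiBH4 (3 equiv), MeOH (3 equiv), THF, 0 °C
Reagents that add atoms: none
Why: Reductive cleavage of the N-acyl oxazolidinone by LiBH4 gives the primary alcohol and releases 1; C7″ is untouched and C8″ keeps its geometry (its descriptor changes from R to S only because C9″ drops in CIP rank).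

Step 8
Reactants: 15 dibenzyl ether of the target
Product: 16 (1S,2S)-1-(4-hydroxy-3-methoxyphenyl)-2-(4-{(1R,3aS,4R,6aS)-4-(4-hydroxy-3,5-dimethoxyphenyl)tetrahydro-1H,3H-furo[3,4-c]furan-1-yl}-2-methoxyphenoxy)propane-1,3-diol (CNP0255927.3)
Conditions: H2 (1 atm), Pd/C (10 wt % Pd, cat.), EtOAc/MeOH, 23 °C, stopped at full conversion
Reagents that add atoms: none
Why: Catalytic hydrogenolysis cleaves the two aryl benzyl ethers much faster than the dialkyl-type benzylic C–O bonds of the furofuran or the benzylic alcohol under neutral conditions; no stereocentre is touched.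

## Compound list

1 | (R)-4-benzyl-1,3-oxazolidin-2-one | O=C1N[C@H](Cc2ccccc2)CO1 | starting material
2 | succinyl chloride | ClC(=O)CCC(Cl)=O | starting material
3 | 1,4-bis[(4R)-4-benzyl-2-oxo-1,3-oxazolidin-3-yl]butane-1,4-dione | O=C(CCC(=O)N1[C@H](Cc2ccccc2)COC1=O)N3[C@H](Cc4ccccc4)COC3=O | intermediate
4 | 4-(benzyloxy)-3,5-dimethoxybenzaldehyde | COc1cc(C=O)cc(OC)c1OCc2ccccc2 | starting material
5 | 4-formyl-2-methoxyphenyl acetate (vanillin acetate) | CC(=O)Oc1ccc(C=O)cc1OC | starting material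
6 | (2R,3R)-2-[(R)-(4-acetoxy-3-methoxyphenyl)(hydroxy)methyl]-3-[(R)-[4-(benzyloxy)-3,5-dimethoxyphenyl](hydroxy)methyl]-1,4-bis[(4R)-4-benzyl-2-oxo-1,3-oxazolidin-3-yl]butane-1,4-dione (bis-aldol diol, not isolated) | CC(=O)Oc1ccc(cc1OC)[C@H](O)[C@H](C(=O)N2[C@H](Cc3ccccc3)COC2=O)[C@@H](C(=O)N4[C@H](Cc5ccccc5)COC4=O)[C@@H](O)c6cc(OC)c(OCc7ccccc7)c(OC)c6 | intermediate
7 | (1R,2R,5R,6R)-2-(4-acetoxy-3-methoxyphenyl)-6-[4-(benzyloxy)-3,5-dimethoxyphenyl]-3,7-dioxabicyclo[3.3.0]octane-4,8-dione | CC(=O)Oc1ccc(cc1OC)[C@@H]2OC(=O)[C@@H]3[C@H]2C(=O)O[C@H]3c4cc(OC)c(OCc5ccccc5)c(OC)c4 | intermediate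
8 | (1R,2R,5R,6R)-2-(4-hydroxy-3-methoxyphenyl)-6-[4-(benzyloxy)-3,5-dimethoxyphenyl]-3,7-dioxabicyclo[3.3.0]octane-4,8-diol (bis-lactol, anomer mixture, not isolated) | Oc1ccc(cc1OC)[C@@H]2OC(O)[C@@H]3[C@H]2C(O)O[C@H]3c4cc(OC)c(OCc5ccccc5)c(OC)c4 | intermediate
9 | 4-[(1R,3aS,4R,6aS)-4-[4-(benzyloxy)-3,5-dimethoxyphenyl]tetrahydro-1H,3H-furo[3,4-c]furan-1-yl]-2-methoxyphenol | Oc1ccc(cc1OC)[C@@H]2OC[C@@H]3[C@H]2CO[C@H]3c4cc(OC)c(OCc5ccccc5)c(OC)c4 | intermediate
10 | bromoacetyl bromide | BrCC(Br)=O | starting material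
11 | (4R)-4-benzyl-3-(2-bromoacetyl)-1,3-oxazolidin-2-one | BrCC(=O)N1[C@H](Cc2ccccc2)COC1=O | intermediate
12 | (4R)-4-benzyl-3-[2-(4-{(1R,3aS,4R,6aS)-4-[4-(benzyloxy)-3,5-dimethoxyphenyl]tetrahydro-1H,3H-furo[3,4-c]furan-1-yl}-2-methoxyphenoxy)acetyl]-1,3-oxazolidin-2-one | O=C(COc1ccc(cc1OC)[C@@H]2OC[C@@H]3[C@H]2CO[C@H]3c4cc(OC)c(OCc5ccccc5)c(OC)c4)N6[C@H](Cc7ccccc7)COC6=O | intermediate
13 | 4-(benzyloxy)-3-methoxybenzaldehyde (O-benzylvanillin) | COc1cc(C=O)ccc1OCc2ccccc2 | starting material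
14 | (4R)-4-benzyl-3-[(2R,3S)-3-[4-(benzyloxy)-3-methoxyphenyl]-3-hydroxy-2-(aryloxy)propanoyl]-1,3-oxazolidin-2-one, aryloxy = the phenoxy group of 9 | COc1cc(ccc1OCc2ccccc2)[C@H](O)[C@H](C(=O)N3[C@H](Cc4ccccc4)COC3=O)Oc5ccc(cc5OC)[C@@H]6OC[C@@H]7[C@H]6CO[C@H]7c8cc(OC)c(OCc9ccccc9)c(OC)c8 | intermediate
15 | (1S,2S)-1-[4-(benzyloxy)-3-methoxyphenyl]-2-(aryloxy)propane-1,3-diol, aryloxy = the phenoxy group of 9 | COc1cc(ccc1OCc2ccccc2)[C@H](O)[C@H](CO)Oc3ccc(cc3OC)[C@@H]4OC[C@@H]5[C@H]4CO[C@H]5c6cc(OC)c(OCc7ccccc7)c(OC)c6 | intermediate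
16 | (1S,2S)-1-(4-hydroxy-3-methoxyphenyl)-2-(4-{(1R,3aS,4R,6aS)-4-(4-hydroxy-3,5-dimethoxyphenyl)tetrahydro-1H,3H-furo[3,4-c]furan-1-yl}-2-methoxyphenoxy)propane-1,3-diol | COc1cc([C@H](O)[C@H](CO)Oc2ccc([C@@H]3OC[C@@H]4[C@H]3CO[C@H]4c3cc(OC)c(O)c(OC)c3)cc2OC)ccc1O | target

## Step count and risk

Total steps: 8. Longest linear sequence: 7 (steps 1, 2, 3, 5, 6, 7, 8); step 4 is a one-step side branch.

The three steps most likely to fail:

**Step 2 (one-pot double aldol/bislactonisation).** The risks are statistical formation of the two symmetrical bis-lactones, a sluggish second aldol at the hindered enolate, and early lactonisation that expels the second auxiliary. The fallback sets out from 3 and comes back at 6, which closes to 7 as in step 2. The two aldols are run as separate, purified operations. Compound 3 is used in twofold excess with Bu2BOTf/iPr2NEt (one equivalent relative to 4) so that mono-enolisation dominates; addition of 4 and a cold non-oxidative work-up give the crude mono-aldol hydroxy bis-imide F1, and unreacted 3 is recovered. Immediate silylation (Et3SiOTf, 2,6-lutidine, CH2Cl2, −78 °C) gives the mono-aldol triethylsilyl ether F2, whose blocked hydroxyl cannot lactonise. An ordinary boron aldol of F2 with 5 gives the bis-aldol mono-triethylsilyl ether F3. HF·pyridine in THF then frees the hydroxyl to give 6.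

**Step 3 (bis-lactone to bis-ether).** The risks are over-reduction by iBu2AlH and BF3-induced ionisation at the electron-rich benzylic C–O bonds, which would cause epimerisation or reductive ring opening. The fallback sets out from 7 and comes back at 9. The rings are opened instead of deoxygenated: LiAlH4 in THF at 0 °C reduces both lactones and the aryl acetate to the phenolic tetraol F4. A catalytic amount of camphorsulfonic acid (CH2Cl2/THF, 0 °C, short time) then ionises both benzylic alcohols, and each primary hydroxyl closes onto the cation trans to the neighbouring ring substituent. This is the kinetic aryl-exo mode of tetraol → furofuran cyclisations and gives 9; C8 and C8′ from step 2 still dictate all four centres.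

**Step 5 (phenol alkylation with the bromoacetyl imide).** The risk is cleavage or acyl transfer at the base-labile imide. The fallback sets out from 9 and comes back at 12. The imide is made by acylating the auxiliary instead of alkylating with it: 9 with methyl bromoacetate (K2CO3, acetone) gives the methyl aryloxyacetate F5. LiOH in THF/H2O gives the aryloxyacetic acid F6. Activation as the pivaloyl mixed anhydride (PivCl, Et3N, THF, −20 °C) and addition of 1 with LiCl gives 12; step 4 is then not needed.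

Further compounds
F1 | step 2 | (4R)-4-benzyl-3-[(2R)-2-{(R)-[4-(benzyloxy)-3,5-dimethoxyphenyl](hydroxy)methyl}-4-[(4R)-4-benzyl-2-oxo-1,3-oxazolidin-3-yl]-4-oxobutanoyl]-1,3-oxazolidin-2-one (mono-aldol hydroxy bis-imide) | COc1cc(cc(OC)c1OCc2ccccc2)[C@H](O)[C@H](C(=O)N3[C@H](Cc4ccccc4)COC3=O)CC(=O)N5[C@H](Cc6ccccc6)COC5=O
F2 | step 2 | triethylsilyl ether of F1 (mono-aldol triethylsilyl ether) | COc1cc(cc(OC)c1OCc2ccccc2)[C@H](O[Si](CC)(CC)CC)[C@H](C(=O)N3[C@H](Cc4ccccc4)COC3=O)CC(=O)N5[C@H](Cc6ccccc6)COC5=O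
F3 | step 2 | mono-triethylsilyl ether of 6 at the hydroxyl next to the 4-(benzyloxy)-3,5-dimethoxyphenyl group (bis-aldol mono-triethylsilyl ether) | CC(=O)Oc1ccc(cc1OC)[C@H](O)[C@H](C(=O)N2[C@H](Cc3ccccc3)COC2=O)[C@@H](C(=O)N4[C@H](Cc5ccccc5)COC4=O)[C@@H](O[Si](CC)(CC)CC)c6cc(OC)c(OCc7ccccc7)c(OC)c6
F4 | step 3 | (1R,2S,3S,4R)-1-(4-hydroxy-3-methoxyphenyl)-4-[4-(benzyloxy)-3,5-dimethoxyphenyl]-2,3-bis(hydroxymethyl)butane-1,4-diol (phenolic tetraol) | Oc1ccc(cc1OC)[C@H](O)[C@H](CO)[C@@H](CO)[C@@H](O)c2cc(OC)c(OCc3ccccc3)c(OC)c2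
F5 | step 5 | methyl 2-(4-{(1R,3aS,4R,6aS)-4-[4-(benzyloxy)-3,5-dimethoxyphenyl]tetrahydro-1H,3H-furo[3,4-c]furan-1-yl}-2-methoxyphenoxy)acetate | COC(=O)COc1ccc(cc1OC)[C@@H]2OC[C@@H]3[C@H]2CO[C@H]3c4cc(OC)c(OCc5ccccc5)c(OC)c4
F6 | step 5 | 2-(4-{(1R,3aS,4R,6aS)-4-[4-(benzyloxy)-3,5-dimethoxyphenyl]tetrahydro-1H,3H-furo[3,4-c]furan-1-yl}-2-methoxyphenoxy)acetic acid | OC(=O)COc1ccc(cc1OC)[C@@H]2OC[C@@H]3[C@H]2CO[C@H]3c4cc(OC)c(OCc5ccccc5)c(OC)c4
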